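**Plan**

- Target read as ent-robinetinidol-(4α→8)-ent-epirobinetinidol-(4α→8)-epicatechin: top unit (2S,3R,4S; 2,3-trans-3,4-cis), middle unit (2S,3S,4S; 2,3-cis-3,4-trans), bottom unit (2R,3R).
- Cuts, in retrosynthetic order: the O-benzyl bonds and one C–Br bond; C4–H of the top unit (back to a C4 carbinol, so that the C4(top)–C8(middle) bond comes from aryl-metal addition to a C4 ketone); C4(middle)–C8(bottom) (flavan-4-yl cation plus epicatechin); and, in ring C of the top-unit flavanone, O1–C8a and C2–C3 together (aldol and SNAr in one operation).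
- Enabling feature: C4 of ring C can be carried as a carbonyl. It acidifies C3–H beside the C3 oxygen (enolate for C2–C3) and lies ortho to C8a of ring A, so a fluorine there is displaced by the new C2 alkoxide (O1–C8a). The same carbonyl later accepts the C8 aryl of the middle unit and is then removed.
- Forward order: the flavanone (ring C closed in one step) is used twice. One part becomes the middle unit (C4 deoxygenation, C3 inversion, C4 re-oxidation) and is joined to benzylated epicatechin. The C8 bromide of that dimer is metalated and added to a second part of the flavanone, then ionic reduction and hydrogenolysis finish. The bromine is the nucleophilic site in the middle unit and a silent passenger in the top unit.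
- Stereochemistry: C2 of both upper units from the chiral ammonium catalyst in the key step; C3 (top) from trans equilibration; C3 (middle) from oxidation and LiBH(sec-Bu)3 reduction; C4 (middle) from arene attack anti to O3; C4 (top) from hydride capture anti to O3 of the 4-aryl cation (aryl first, hydride second, hence 3,4-cis); bottom unit from (−)-epicatechin.

Key step: step 5

Assumption: the cinchonidinium salt is taken to favour the 2S series; should the sense be opposite, the pseudo-enantiomeric cinchoninium salt would serve under the same conditions.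

**Route**

Step 1
Reactants: 1 2-bromo-3-fluorophenol
Product: 2 1-(benzyloxy)-2-bromo-3-fluorobenzene
Conditions: BnBr, K2CO3, DMF, rt
Reagents that add atoms: benzyl bromide, BrCc1ccccc1
Why: Williamson ether synthesis on the phenoxide installs the benzyl group that every phenol carries until the final hydrogenolysis.

Step 2
Reactants: 2 1-(benzyloxy)-2-bromo-3-fluorobenzene
Product: 3 1-(benzyloxy)-2-bromo-3-fluoro-4-iodobenzene
Conditions: N-iodosuccinimide, TFA (10 mol %), MeCN, rt
Reagents that add atoms: N-iodosuccinimide, O=C1CCC(=O)N1I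
Why: Electrophilic aromatic iodination should go para to the benzyloxy group, the strongest donor, at the carbon that is also ortho to fluorine, and gives a carbon–iodine bond that exchanges with magnesium faster than the carbon–bromine bond.

Step 3
Reactants: 4 4-methoxybenzyl alcohol; 5 2-chloro-N-methoxy-N-methylacetamide
Product: 6 N-methoxy-2-[(4-methoxybenzyl)oxy]-N-methylacetamide
Conditions: NaH, THF, 0 °C to rt
Reagents that add atoms: none
Why: Williamson etherification (SN2 of the sodium alkoxide at the activated α-chloro amide carbon) gives the glycolate Weinreb amide whose 4-methoxybenzyl (PMB) group is later released by the acidic reductions.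

Step 4
Reactants: 3 1-(benzyloxy)-2-bromo-3-fluoro-4-iodobenzene; 6 N-methoxy-2-[(4-methoxybenzyl)oxy]-N-methylacetamide
Product: 8 1-[4-(benzyloxy)-3-bromo-2-fluorophenyl]-2-[(4-methoxybenzyl)oxy]ethan-1-one, via arylmagnesium chloride 7 (not isolated)
Conditions: i-PrMgCl·LiCl, THF, −40 °C; then 6, −40 to 0 °C; aq NH4Cl
Reagents that add atoms: none
Why: Iodine–magnesium exchange should be selective for the iodide over the bromide at low temperature, where the ortho-fluoro Grignard reagent is stable, and the Weinreb ketone synthesis stops at the ketone through the chelated tetrahedral adduct.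

Step 5
Reactants: 8 1-[4-(benzyloxy)-3-bromo-2-fluorophenyl]-2-[(4-methoxybenzyl)oxy]ethan-1-one; 9 3,4,5-tris(benzyloxy)benzaldehyde
Product: 11 (2S,3S)-7-(benzyloxy)-8-bromo-3-[(4-methoxybenzyl)oxy]-2-[3,4,5-tris(benzyloxy)phenyl]chroman-4-one, via anti-aldolate 10 (not isolated)
Conditions: 9 (1.2 equiv), O-allyl-N-(9-anthracenylmethyl)cinchonidinium bromide (10 mol %), CsOH·H2O (1.5 equiv), toluene/CH2Cl2 7:3, −40 to 0 °C
Reagents that add atoms: none
Why: Proposed new method: under solid–liquid phase transfer the chiral ammonium enolate of 8 adds to aldehyde 9 (aldol, forming C2–C3) and the aldolate oxygen then displaces fluoride from C8a of ring A by addition–elimination through a Meisenheimer adduct that the ortho C4 carbonyl stabilises (SNAr, forming O1–C8a), which closes ring C by a 6-exo attack of the tethered alkoxide on the ipso carbon. The closest known reaction types are the phase-transfer Darzens condensation of α-halo ketones, in which a reversible aldol is followed by ring closure of the aldolate inside a chiral ion pair, the phase-transfer aldol of glycine imines, and the intramolecular SNAr etherification of ortho-fluoroaryl ketones; what is new is their union, with an aryl fluoride in place of the alkyl halide. C2 should be set as S by the catalyst, because the aldol is reversible while the SNAr is not, so the C2-epimeric aldolates equilibrate and the cinchonidinium cation paired with the alkoxide selects the one that cyclises (dynamic kinetic asymmetric transformation). C3 should be set as S by thermodynamic control, because it stays enolisable in 11 and settles trans to the C2 aryl group with both substituents equatorial. The step needs SNAr to outrun dehydration of the aldolate to the chalcone and base-induced ring opening of the product, which the low temperature and the activation of C8a by the ortho carbonyl and the flanking bromine should secure; the bromide at C8 is meta to the carbonyl and should not be displaced.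

Step 6
Reactants: 11 (2S,3S)-7-(benzyloxy)-8-bromo-3-[(4-methoxybenzyl)oxy]-2-[3,4,5-tris(benzyloxy)phenyl]chroman-4-one
Product: 12 (2S,3R)-7-(benzyloxy)-8-bromo-2-[3,4,5-tris(benzyloxy)phenyl]chroman-3-ol (2,3-trans)
Conditions: Et3SiH (6 equiv), TFA, CH2Cl2, 0 °C to rt
Reagents that add atoms: none
Why: Ionic hydrogenation (Kursanov–Parnes type) should reduce the electron-rich aryl ketone to the methylene through the benzylic cation while TFA cleaves the PMB ether, whose cation the silane traps, and C2 and C3 are not touched.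

Step 7
Reactants: 12 (2S,3R)-7-(benzyloxy)-8-bromo-2-[3,4,5-tris(benzyloxy)phenyl]chroman-3-ol
Product: 13 (2S)-7-(benzyloxy)-8-bromo-2-[3,4,5-tris(benzyloxy)phenyl]chroman-3-one
Conditions: Dess–Martin periodinane, CH2Cl2, rt
Reagents that add atoms: none
Why: Dess–Martin oxidation of the secondary alcohol proceeds under near-neutral conditions that should not epimerise the enolisable C2 of the flavan-3-one, which is used at once.

Step 8
Reactants: 13 (2S)-7-(benzyloxy)-8-bromo-2-[3,4,5-tris(benzyloxy)phenyl]chroman-3-one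
Product: 14 (2S,3S)-7-(benzyloxy)-8-bromo-2-[3,4,5-tris(benzyloxy)phenyl]chroman-3-ol (2,3-cis)
Conditions: LiBH(sec-Bu)3, THF, −78 °C
Reagents that add atoms: none
Why: The bulky hydride should attack the C3 ketone from the face opposite the C2 aryl group (substrate control) and give the axial 2,3-cis alcohol, the same oxidation–reduction that turns catechin ethers into epicatechin ethers.

Step 9
Reactants: 14 (2S,3S)-7-(benzyloxy)-8-bromo-2-[3,4,5-tris(benzyloxy)phenyl]chroman-3-ol
Product: 15 (2S,3S)-3,7-bis(benzyloxy)-8-bromo-2-[3,4,5-tris(benzyloxy)phenyl]chromane (2,3-cis)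
Conditions: NaH, BnBr, Bu4NI (5 mol %), DMF, 0 °C to rt
Reagents that add atoms: benzyl bromide, BrCc1ccccc1
Why: Williamson benzylation of the sodium alkoxide masks the 3-hydroxyl before the organolithium chemistry.

Step 10
Reactants: 15 (2S,3S)-3,7-bis(benzyloxy)-8-bromo-2-[3,4,5-tris(benzyloxy)phenyl]chromane
Product: 16 (2S,3S,4R)-3,7-bis(benzyloxy)-8-bromo-4-(2-ethoxyethoxy)-2-[3,4,5-tris(benzyloxy)phenyl]chromane (2,3-cis-3,4-trans)
Conditions: DDQ (2 equiv), 2-ethoxyethanol (5 equiv), CH2Cl2, rt
Reagents that add atoms: 2-ethoxyethanol, CCOCCO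
Why: DDQ should abstract hydride from benzylic C4, which O1 (ortho) and the 7-benzyloxy group (para) activate, and the alcohol traps the cation anti to the C3 benzyloxy group (oxidative benzylic etherification, substrate control).

Step 11
Reactants: 17 (−)-epicatechin
Product: 18 5,7,3',4'-tetra-O-benzyl-(−)-epicatechin
Conditions: BnBr (4.4 equiv), K2CO3, DMF, 0 °C to rt
Reagents that add atoms: benzyl bromide, BrCc1ccccc1
Why: Williamson benzylation under carbonate is selective for the four phenols over the secondary alcohol and mild enough to leave C2 unchanged.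

Step 12
Reactants: 18 5,7,3',4'-tetra-O-benzyl-(−)-epicatechin
Product: 19 3,5,7,3',4'-penta-O-benzyl-(−)-epicatechin
Conditions: NaH, BnBr, DMF, 0 °C to rt
Reagents that add atoms: benzyl bromide, BrCc1ccccc1
Why: Williamson benzylation of the remaining 3-hydroxyl gives a nucleophile without acidic protons for the later lithiation.

Step 13
Reactants: 16 (2S,3S,4R)-3,7-bis(benzyloxy)-8-bromo-4-(2-ethoxyethoxy)-2-[3,4,5-tris(benzyloxy)phenyl]chromane; 19 3,5,7,3',4'-penta-O-benzyl-(−)-epicatechin
Product: 20 8-bromo-ent-epirobinetinidol-(4α→8)-epicatechin deca-O-benzyl ether (middle unit 2S,3S,4S with 3,4-trans; bottom unit 2R,3R; bromine on C8 of ring A of the middle unit)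
Conditions: 19 (3 equiv), TMSOTf (0.3 equiv), CH2Cl2, −78 to −30 °C; Et3N quench
Reagents that add atoms: none
Why: Lewis-acid ionisation of the C4 ether gives the flavan-4-yl cation, which C8 of the phloroglucinol-type ring A of 19 should attack (Friedel–Crafts alkylation) on the face opposite the cis-disposed C2 aryl and C3 benzyloxy groups, setting C4 of the middle unit 3,4-trans.

Step 14
Reactants: 20 8-bromo-ent-epirobinetinidol-(4α→8)-epicatechin deca-O-benzyl ether; 11 (2S,3S)-7-(benzyloxy)-8-bromo-3-[(4-methoxybenzyl)oxy]-2-[3,4,5-tris(benzyloxy)phenyl]chroman-4-one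
Product: 23 C4 carbinol of the protected trimer (top unit: 4-hydroxy-4-aryl flavan bearing 3-O-PMB and 8-Br; aryl trans to the PMB ether as the expected major C4 epimer), via aryllithium 21 (not isolated), via arylcerium dichloride 22 (not isolated)
Conditions: t-BuLi (2.1 equiv), THF, −78 °C; CeCl3 (anhydrous, 1.5 equiv), −78 °C; then 11 (1.5 equiv), −78 to −20 °C; aq NH4Cl
Reagents that add atoms: none
Why: Bromine–lithium exchange places the nucleophilic carbon at C8 of ring A of the middle unit, a site that electrophilic substitution would not select, and the organocerium reagent should add to the enolisable ketone without deprotonating C3 (1,2-addition of an aryl metal to a flavanone); the C4 configuration formed here is erased in step 15.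

Step 15
Reactants: 23 C4 carbinol of the protected trimer
Product: 24 8-bromo-ent-robinetinidol-(4α→8)-ent-epirobinetinidol-(4α→8)-epicatechin tetradeca-O-benzyl ether (free 3-OH on the top unit; top unit 2S,3R,4S; bromine on C8 of ring A of the top unit)
Conditions: Et3SiH (20 equiv), TFA, CH2Cl2, −40 to 0 °C
Reagents that add atoms: none
Why: Ionic hydrogenation of the tertiary diaryl carbinol: TFA ionises C4 to a cation stabilised by both electron-rich rings, Et3SiH should deliver hydride to the face anti to the C3 oxygen so that the aryl group ends cis to O3 (3,4-cis and 2,4-trans, substrate control), and the PMB ether is cleaved in the same medium.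

Step 16
Reactants: 24 8-bromo-ent-robinetinidol-(4α→8)-ent-epirobinetinidol-(4α→8)-epicatechin tetradeca-O-benzyl ether
Product: 25 ent-robinetinidol-(4α→8)-ent-epirobinetinidol-(4α→8)-epicatechin (CNP0115797.3)
Conditions: H2 (1 atm), Pd(OH)2 on carbon, NaOAc (1.5 equiv), THF/MeOH/H2O, rt
Reagents that add atoms: none
Why: Catalytic hydrogenolysis should cleave the fourteen benzyl ethers and the aryl bromide of the top unit in one operation without touching the stereocentres.

**Compound list**

1 | 2-bromo-3-fluorophenol | Oc1cccc(F)c1Br | starting material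
2 | 1-(benzyloxy)-2-bromo-3-fluorobenzene | Fc1cccc(OCc2ccccc2)c1Br | intermediate
3 | 1-(benzyloxy)-2-bromo-3-fluoro-4-iodobenzene | Fc1c(I)ccc(OCc2ccccc2)c1Br | intermediate
4 | 4-methoxybenzyl alcohol | COc1ccc(CO)cc1 | starting material
5 | 2-chloro-N-methoxy-N-methylacetamide | CON(C)C(=O)CCl | starting material
6 | N-methoxy-2-[(4-methoxybenzyl)oxy]-N-methylacetamide | CON(C)C(=O)COCc1ccc(OC)cc1 | intermediate
7 | [4-(benzyloxy)-3-bromo-2-fluorophenyl]magnesium chloride (LiCl complex, not isolated) | Fc1c([Mg]Cl)ccc(OCc2ccccc2)c1Br | intermediate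
8 | 1-[4-(benzyloxy)-3-bromo-2-fluorophenyl]-2-[(4-methoxybenzyl)oxy]ethan-1-one | COc1ccc(COCC(=O)c2ccc(OCc3ccccc3)c(Br)c2F)cc1 | intermediate
9 | 3,4,5-tris(benzyloxy)benzaldehyde | O=Cc1cc(OCc2ccccc2)c(OCc2ccccc2)c(OCc2ccccc2)c1 | starting material
10 | (2S,3S)-1-[4-(benzyloxy)-3-bromo-2-fluorophenyl]-3-hydroxy-2-[(4-methoxybenzyl)oxy]-3-[3,4,5-tris(benzyloxy)phenyl]propan-1-one (anti aldolate, drawn as the alcohol; not isolated) | O[C@@H](c1cc(OCc2ccccc2)c(OCc2ccccc2)c(OCc2ccccc2)c1)[C@H](OCc1ccc(OC)cc1)C(=O)c1ccc(OCc2ccccc2)c(Br)c1F | intermediate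
11 | (2S,3S)-7-(benzyloxy)-8-bromo-3-[(4-methoxybenzyl)oxy]-2-[3,4,5-tris(benzyloxy)phenyl]chroman-4-one (2,3-trans) | C(c3ccccc3)Oc1ccc2c(c1Br)O[C@@H](c3cc(OCc4ccccc4)c(OCc4ccccc4)c(OCc4ccccc4)c3)[C@H](OCc3ccc(OC)cc3)C2=O | intermediate
12 | (2S,3R)-7-(benzyloxy)-8-bromo-2-[3,4,5-tris(benzyloxy)phenyl]chroman-3-ol (2,3-trans) | C(c3ccccc3)Oc1ccc2c(c1Br)O[C@@H](c3cc(OCc4ccccc4)c(OCc4ccccc4)c(OCc4ccccc4)c3)[C@H](O)C2 | intermediate
13 | (2S)-7-(benzyloxy)-8-bromo-2-[3,4,5-tris(benzyloxy)phenyl]chroman-3-one | C(c3ccccc3)Oc1ccc2c(c1Br)O[C@@H](c3cc(OCc4ccccc4)c(OCc4ccccc4)c(OCc4ccccc4)c3)C(=O)C2 | intermediate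
14 | (2S,3S)-7-(benzyloxy)-8-bromo-2-[3,4,5-tris(benzyloxy)phenyl]chroman-3-ol (2,3-cis) | C(c3ccccc3)Oc1ccc2c(c1Br)O[C@@H](c3cc(OCc4ccccc4)c(OCc4ccccc4)c(OCc4ccccc4)c3)[C@@H](O)C2 | intermediate
15 | (2S,3S)-3,7-bis(benzyloxy)-8-bromo-2-[3,4,5-tris(benzyloxy)phenyl]chromane (2,3-cis) | C(c3ccccc3)Oc1ccc2c(c1Br)O[C@@H](c3cc(OCc4ccccc4)c(OCc4ccccc4)c(OCc4ccccc4)c3)[C@@H](OCc3ccccc3)C2 | intermediate
16 | (2S,3S,4R)-3,7-bis(benzyloxy)-8-bromo-4-(2-ethoxyethoxy)-2-[3,4,5-tris(benzyloxy)phenyl]chromane (2,3-cis-3,4-trans) | C(c3ccccc3)Oc1ccc2c(c1Br)O[C@@H](c3cc(OCc4ccccc4)c(OCc4ccccc4)c(OCc4ccccc4)c3)[C@@H](OCc3ccccc3)[C@@H]2OCCOCC | intermediate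
17 | (−)-epicatechin, (2R,3R) | Oc1cc(O)c2c(c1)O[C@H](c1ccc(O)c(O)c1)[C@H](O)C2 | starting material
18 | 5,7,3',4'-tetra-O-benzyl-(−)-epicatechin | C(c3ccccc3)Oc1cc(OCc3ccccc3)c2c(c1)O[C@H](c3ccc(OCc4ccccc4)c(OCc4ccccc4)c3)[C@H](O)C2 | intermediate
19 | 3,5,7,3',4'-penta-O-benzyl-(−)-epicatechin | C(c3ccccc3)Oc1cc(OCc3ccccc3)c2c(c1)O[C@H](c3ccc(OCc4ccccc4)c(OCc4ccccc4)c3)[C@H](OCc3ccccc3)C2 | intermediate
20 | 8-bromo-ent-epirobinetinidol-(4α→8)-epicatechin deca-O-benzyl ether (middle unit 2S,3S,4S; bottom unit 2R,3R; Br on C8 of ring A of the middle unit) | Brc1c(OCc3ccccc3)ccc2c1O[C@@H](c3cc(OCc4ccccc4)c(OCc4ccccc4)c(OCc4ccccc4)c3)[C@@H](OCc3ccccc3)[C@@H]2c1c(OCc3ccccc3)cc(OCc3ccccc3)c2c1O[C@H](c3ccc(OCc4ccccc4)c(OCc4ccccc4)c3)[C@H](OCc3ccccc3)C2 | intermediate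
21 | C8-lithio analogue of 20 (lithium in place of bromine; not isolated) | [Li]c1c(OCc3ccccc3)ccc2c1O[C@@H](c3cc(OCc4ccccc4)c(OCc4ccccc4)c(OCc4ccccc4)c3)[C@@H](OCc3ccccc3)[C@@H]2c1c(OCc3ccccc3)cc(OCc3ccccc3)c2c1O[C@H](c3ccc(OCc4ccccc4)c(OCc4ccccc4)c3)[C@H](OCc3ccccc3)C2 | intermediate
22 | C8-dichlorocerio analogue of 20 (CeCl2 in place of bromine; not isolated) | Cl[Ce](Cl)c1c(OCc3ccccc3)ccc2c1O[C@@H](c3cc(OCc4ccccc4)c(OCc4ccccc4)c(OCc4ccccc4)c3)[C@@H](OCc3ccccc3)[C@@H]2c1c(OCc3ccccc3)cc(OCc3ccccc3)c2c1O[C@H](c3ccc(OCc4ccccc4)c(OCc4ccccc4)c3)[C@H](OCc3ccccc3)C2 | intermediate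
23 | C4 carbinol of the protected trimer: C8 of ring A of the middle unit of 20 bonded to C4 of 11, which carries OH; top unit keeps 3-O-PMB (trans to the C2 aryl) and 8-Br; new aryl trans, OH cis to the PMB ether | C(c3ccccc3)Oc1ccc2c(c1Br)O[C@@H](c3cc(OCc4ccccc4)c(OCc4ccccc4)c(OCc4ccccc4)c3)[C@H](OCc3ccc(OC)cc3)[C@@]2(O)c1c(OCc3ccccc3)ccc2c1O[C@@H](c3cc(OCc4ccccc4)c(OCc4ccccc4)c(OCc4ccccc4)c3)[C@@H](OCc3ccccc3)[C@@H]2c1c(OCc3ccccc3)cc(OCc3ccccc3)c2c1O[C@H](c3ccc(OCc4ccccc4)c(OCc4ccccc4)c3)[C@H](OCc3ccccc3)C2 | intermediate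
24 | 8-bromo-ent-robinetinidol-(4α→8)-ent-epirobinetinidol-(4α→8)-epicatechin tetradeca-O-benzyl ether, free 3-OH on the top unit (top 2S,3R,4S; middle 2S,3S,4S; bottom 2R,3R; Br on C8 of ring A of the top unit) | C(c3ccccc3)Oc1ccc2c(c1Br)O[C@@H](c3cc(OCc4ccccc4)c(OCc4ccccc4)c(OCc4ccccc4)c3)[C@H](O)[C@@H]2c1c(OCc3ccccc3)ccc2c1O[C@@H](c3cc(OCc4ccccc4)c(OCc4ccccc4)c(OCc4ccccc4)c3)[C@@H](OCc3ccccc3)[C@@H]2c1c(OCc3ccccc3)cc(OCc3ccccc3)c2c1O[C@H](c3ccc(OCc4ccccc4)c(OCc4ccccc4)c3)[C@H](OCc3ccccc3)C2 | intermediate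
25 | ent-robinetinidol-(4α→8)-ent-epirobinetinidol-(4α→8)-epicatechin, CNP0115797.3 (top 2S,3R,4S; middle 2S,3S,4S; bottom 2R,3R) | Oc1ccc2c(c1)O[C@@H](c1cc(O)c(O)c(O)c1)[C@H](O)[C@@H]2c1c(O)ccc2c1O[C@@H](c1cc(O)c(O)c(O)c1)[C@@H](O)[C@@H]2c1c(O)cc(O)c2c1O[C@H](c1ccc(O)c(O)c1)[C@H](O)C2 | target

**Count**

Total steps: 16. Longest linear sequence: 13 steps (steps 1, 2, 4, 5, 6, 7, 8, 9, 10, 13, 14, 15, 16).

**Steps most likely to fail**

Step 5 (proposed new method). What may go wrong: insufficient discrimination between the C2-epimeric aldolates in the ion pair, dehydration of the aldolate instead of ring closure, or racemisation of the product by base-induced opening of ring C. The fallback uses known reactions, stepwise and racemic, followed by resolution; it sets out from 8 and 9 and comes back at 11. The lithium enolate of 8 (LiHMDS, THF, −78 °C) would be added to 9 to give the racemic aldol adduct F1 as a syn/anti mixture. K2CO3 in DMF at room temperature would then close ring C by intramolecular SNAr and equilibrate C3, giving the racemic trans flavanone, that is 11 together with its (2R,3R) enantiomer F2. Kinetic resolution by asymmetric transfer hydrogenation (RuCl(p-cymene)[TsDPEN], the antipode that reduces the 2R ketone, HCO2H/Et3N) would convert F2 into the flavan-4-ol F3 and leave 11, which is separated by chromatography.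

Step 14. What may go wrong: enolisation and ring opening of the ketone by the basic aryl metal, or slow addition of the hindered dimeric nucleophile. The fallback inverts the order of assembly; it sets out from 16 and 11 and comes back at 24. The monomeric bromide 16, which can be used in excess, would be lithiated and transmetalated to cerium as in step 14 and added to 11 to give the dimeric carbinol F4. Et3SiH and TFA at −40 °C would reduce the tertiary diaryl carbinol and cleave the PMB ether while the secondary C4 ether of the middle unit survives, giving the 4-(2-ethoxyethoxy) dimer F5. TMSOTf-promoted coupling of F5 with 19, as in step 13, would then give 24.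

Step 15. What may go wrong: poor facial selectivity of hydride capture, loss of the C3 proton from the cation (enol ether formation and scrambling at C3), or alkylation of the electron-rich rings by the 4-methoxybenzyl cation. The fallback goes through the C4 radical and not the cation; it sets out from 23 and comes back at 25. The potassium alkoxide of 23 (KHMDS, THF, −78 °C) would be acylated with methyl chlorooxoacetate to the tertiary methyl oxalate F6. Bu3SnH and AIBN in toluene at 90 °C would cleave the C4–O bond homolytically (Barton–McCombie-type deoxygenation of a tertiary oxalate); the diarylmethyl radical should take hydrogen from the bulky stannane on the face anti to the C3 ether, and the excess stannane also reduces the aryl bromide, giving the debrominated 3-O-PMB trimer F7. The conditions of step 16 would remove the PMB group together with the benzyl groups and give 25.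

**Further compounds**

F1 | step 5 | racemic aldol adduct of 8 and 9 (syn/anti mixture): 1-[4-(benzyloxy)-3-bromo-2-fluorophenyl]-3-hydroxy-2-[(4-methoxybenzyl)oxy]-3-[3,4,5-tris(benzyloxy)phenyl]propan-1-one | OC(c1cc(OCc2ccccc2)c(OCc2ccccc2)c(OCc2ccccc2)c1)C(OCc1ccc(OC)cc1)C(=O)c1ccc(OCc2ccccc2)c(Br)c1F
F2 | step 5 | (2R,3R)-7-(benzyloxy)-8-bromo-3-[(4-methoxybenzyl)oxy]-2-[3,4,5-tris(benzyloxy)phenyl]chroman-4-one (enantiomer of 11) | C(c3ccccc3)Oc1ccc2c(c1Br)O[C@H](c3cc(OCc4ccccc4)c(OCc4ccccc4)c(OCc4ccccc4)c3)[C@@H](OCc3ccc(OC)cc3)C2=O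
F3 | step 5 | (2R,3S,4R)-7-(benzyloxy)-8-bromo-3-[(4-methoxybenzyl)oxy]-2-[3,4,5-tris(benzyloxy)phenyl]chroman-4-ol (2,3-trans-3,4-trans) | C(c3ccccc3)Oc1ccc2c(c1Br)O[C@H](c3cc(OCc4ccccc4)c(OCc4ccccc4)c(OCc4ccccc4)c3)[C@@H](OCc3ccc(OC)cc3)[C@@H]2O
F4 | step 14 | dimeric carbinol: C8 of ring A of 16 bonded to C4 of 11, which carries OH; top unit 3-O-PMB and 8-Br; middle unit keeps its 4-(2-ethoxyethoxy) group | C(c3ccccc3)Oc1ccc2c(c1Br)O[C@@H](c3cc(OCc4ccccc4)c(OCc4ccccc4)c(OCc4ccccc4)c3)[C@H](OCc3ccc(OC)cc3)[C@@]2(O)c1c(OCc3ccccc3)ccc2c1O[C@@H](c3cc(OCc4ccccc4)c(OCc4ccccc4)c(OCc4ccccc4)c3)[C@@H](OCc3ccccc3)[C@@H]2OCCOCC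
F5 | step 14 | 8-bromo-ent-robinetinidol-(4α→8)-4-(2-ethoxyethoxy)-ent-epirobinetinidol nona-O-benzyl ether, free 3-OH on the top unit | C(c3ccccc3)Oc1ccc2c(c1Br)O[C@@H](c3cc(OCc4ccccc4)c(OCc4ccccc4)c(OCc4ccccc4)c3)[C@H](O)[C@@H]2c1c(OCc3ccccc3)ccc2c1O[C@@H](c3cc(OCc4ccccc4)c(OCc4ccccc4)c(OCc4ccccc4)c3)[C@@H](OCc3ccccc3)[C@@H]2OCCOCC
F6 | step 15 | methyl oxalate ester of the C4 hydroxyl of 23 | C(c3ccccc3)Oc1ccc2c(c1Br)O[C@@H](c3cc(OCc4ccccc4)c(OCc4ccccc4)c(OCc4ccccc4)c3)[C@H](OCc3ccc(OC)cc3)[C@@]2(OC(=O)C(=O)OC)c1c(OCc3ccccc3)ccc2c1O[C@@H](c3cc(OCc4ccccc4)c(OCc4ccccc4)c(OCc4ccccc4)c3)[C@@H](OCc3ccccc3)[C@@H]2c1c(OCc3ccccc3)cc(OCc3ccccc3)c2c1O[C@H](c3ccc(OCc4ccccc4)c(OCc4ccccc4)c3)[C@H](OCc3ccccc3)C2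
F7 | step 15 | ent-robinetinidol-(4α→8)-ent-epirobinetinidol-(4α→8)-epicatechin tetradeca-O-benzyl ether with 3-O-PMB on the top unit (no bromine) | C(c3ccccc3)Oc1ccc2c(c1)O[C@@H](c3cc(OCc4ccccc4)c(OCc4ccccc4)c(OCc4ccccc4)c3)[C@H](OCc3ccc(OC)cc3)[C@@H]2c1c(OCc3ccccc3)ccc2c1O[C@@H](c3cc(OCc4ccccc4)c(OCc4ccccc4)c(OCc4ccccc4)c3)[C@@H](OCc3ccccc3)[C@@H]2c1c(OCc3ccccc3)cc(OCc3ccccc3)c2c1O[C@H](c3ccc(OCc4ccccc4)c(OCc4ccccc4)c3)[C@H](OCc3ccccc3)C2
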